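**Plan**
- Retrosynthes: the ring B pyran is cut first (O1–C2 and C4–C4a, giving a phenol and 3-methylbut-2-enal), then the ring B benzene ring is opened at C8–C8a.
- This opening is possible because the ring B arene has its oxygens on C5, C7 and C8a, alternating with C6, C8 and C4a (phloroglucinol pattern), and C8 carries the stereocentre. The ring is therefore a folded 3,5-dioxo ester, used here as its bis(methyl enol ether).
- The open chain is cut at ring B C6–C7 (acylation of lithiated methyl 3-methoxybut-2-enoate by a Weinreb amide) and at the bond from the stereocentre to the alkene (alkenylboron 1,4-addition to methyl crotonate).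
- Forward order: ring A pyran (propargyl ether rearrangement), alkyne, (E)-alkenylboronic acid, chain assembly, ring B arene, ring B pyran.
- The single stereocentre is set by the rhodium/chiral diene addition and is never α to a carbonyl afterwards; the E alkene comes from syn hydroboration.

Key step: step 10

Remark: the (1S,4S) hand of the diene ligand in step 5 is assigned from the usual facial model for (E)-enoates (attack on the α-si face); if the first run shows the opposite sense, the (1R,4R) ligand is used.
Remark: chain locants C1–C9 in steps 8–10 refer to the nonanoate chain (C1 = ester carbon, C7 = stereocentre); ring locants refer to the 2H-chromene.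

Step 1
Reactants: 1 2-hydroxy-4,6-dimethoxybenzaldehyde; 2 3-chloro-3-methylbut-1-yne
Product: 3 2,4-dimethoxy-6-[(2-methylbut-3-yn-2-yl)oxy]benzaldehyde
Conditions: DBU, CuCl2·2H2O (1 mol %), MeCN, 0 °C → rt
Reagents that add atoms: none
Why: Copper-catalysed propargylic etherification of the phenol with the tertiary propargylic chloride, which works for hindered and hydrogen-bonded phenols and leaves the aldehyde alone.

Step 2
Reactants: 3 2,4-dimethoxy-6-[(2-methylbut-3-yn-2-yl)oxy]benzaldehyde
Product: 4 5,7-dimethoxy-2,2-dimethyl-2H-chromene-8-carbaldehyde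
Conditions: PhNEt2, 180 °C
Reagents that add atoms: none
Why: Aromatic propargyl Claisen rearrangement to C5, the only free ortho carbon of 3, followed in the same pot by 1,5-hydrogen shift and oxa-6π electrocyclisation, gives the 2,2-dimethyl-2H-chromene with the formyl group necessarily on C8.

Step 3
Reactants: 4 5,7-dimethoxy-2,2-dimethyl-2H-chromene-8-carbaldehyde
Product: 5 8-ethynyl-5,7-dimethoxy-2,2-dimethyl-2H-chromene
Conditions: MeC(O)C(N2)P(O)(OMe)2, K2CO3, MeOH, 0 °C → rt
Reagents that add atoms: dimethyl (1-diazo-2-oxopropyl)phosphonate, CC(=O)C(=[N+]=[N-])P(=O)(OC)OC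
Why: The Ohira–Bestmann form of the Seyferth–Gilbert homologation turns the aryl aldehyde into the terminal alkyne under K2CO3/MeOH, conditions to which the chromene and the methyl ethers are inert.

Step 4
Reactants: 5 8-ethynyl-5,7-dimethoxy-2,2-dimethyl-2H-chromene
Product: 7 [(E)-2-(5,7-dimethoxy-2,2-dimethyl-2H-chromen-8-yl)ethenyl]boronic acid, via alkenyl catecholboronate 6 (not isolated)
Conditions: catecholborane (1.1 equiv), THF, 65 °C; then H2O, rt
Reagents that add atoms: catecholborane, B1Oc2ccccc2O1; water, O
Why: Syn, anti-Markovnikov hydroboration of the terminal alkyne by catecholborane fixes the E geometry, the alkyne reacting far faster than the hindered cis-disubstituted chromene alkene, and water hydrolyses the boronate to the boronic acid.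

Step 5
Reactants: 7 [(E)-2-(5,7-dimethoxy-2,2-dimethyl-2H-chromen-8-yl)ethenyl]boronic acid; 8 methyl (2E)-but-2-enoate (methyl crotonate, used in excess)
Product: 9 methyl (3R,4E)-5-(5,7-dimethoxy-2,2-dimethyl-2H-chromen-8-yl)-3-methylpent-4-enoate
Conditions: [RhCl(C2H4)2]2 (2.5 mol %), (1S,4S)-2,5-diphenylbicyclo[2.2.2]octa-2,5-diene (5.5 mol %), KOH (0.2 equiv), 1,4-dioxane/H2O 10:1, 40 °C
Reagents that add atoms: none
Why: Hayashi–Miyaura rhodium-catalysed asymmetric 1,4-addition, in which the alkenyl group passes from boron to rhodium with retention of E geometry and the crotonate inserts into the alkenyl–rhodium bond on the face left open by the C2-symmetric diene ligand, which sets C3 as R.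

Step 6
Reactants: 9 methyl (3R,4E)-5-(5,7-dimethoxy-2,2-dimethyl-2H-chromen-8-yl)-3-methylpent-4-enoate
Product: 10 (3R,4E)-5-(5,7-dimethoxy-2,2-dimethyl-2H-chromen-8-yl)-N-methoxy-N,3-dimethylpent-4-enamide
Conditions: MeNH(OMe)·HCl, i-PrMgCl, THF, −20 → 0 °C
Reagents that add atoms: N,O-dimethylhydroxylamine hydrochloride, CNOC.Cl
Why: Aminolysis of the methyl ester by the chloromagnesium amide of N,O-dimethylhydroxylamine (Weinreb amide formation) stops at the amide, and the β stereocentre cannot epimerise.

Step 7
Reactants: 11 methyl 3-oxobutanoate (methyl acetoacetate)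
Product: 12 methyl (2E)-3-methoxybut-2-enoate
Conditions: HC(OMe)3, H2SO4 (cat.), MeOH, rt; distillation
Reagents that add atoms: trimethyl orthoformate, COC(OC)OC
Why: Acid-catalysed enol ether formation from the β-keto ester through its dimethyl ketal gives the thermodynamically preferred E isomer, which is purified by distillation.

Step 8
Reactants: 12 methyl (2E)-3-methoxybut-2-enoate; 10 (3R,4E)-5-(5,7-dimethoxy-2,2-dimethyl-2H-chromen-8-yl)-N-methoxy-N,3-dimethylpent-4-enamide
Product: 14 methyl (2E,7R,8E)-9-(5,7-dimethoxy-2,2-dimethyl-2H-chromen-8-yl)-3-methoxy-7-methyl-5-oxonona-2,8-dienoate, via lithium dienolate 13 (not isolated)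
Conditions: 12 (2 equiv), LiN(i-Pr)2 (2 equiv, commercial solution), THF, −78 °C; then 10, −78 → −40 °C; aq NH4Cl
Reagents that add atoms: none
Why: Vinylogous Claisen-type acylation in which the lithium dienolate of the 3-methoxy enoate reacts at its γ carbon with the Weinreb amide, whose chelated tetrahedral adduct prevents a second addition and releases the ketone only on work-up, with the C2=C3 bond expected back in conjugation as E.

Step 9
Reactants: 14 methyl (2E,7R,8E)-9-(5,7-dimethoxy-2,2-dimethyl-2H-chromen-8-yl)-3-methoxy-7-methyl-5-oxonona-2,8-dienoate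
Product: 16 methyl (2E,4E,7R,8E)-9-(5,7-dimethoxy-2,2-dimethyl-2H-chromen-8-yl)-3,5-dimethoxy-7-methylnona-2,4,8-trienoate, via potassium enolate 15 (not isolated)
Conditions: KN(SiMe3)2 (1.05 equiv), 18-crown-6, THF, −78 °C; then CF3SO3Me, −78 °C
Reagents that add atoms: methyl trifluoromethanesulfonate, COS(=O)(=O)C(F)(F)F
Why: Enolate O-alkylation, in which deprotonation at C4 (flanked by the ketone and the enoate) gives a delocalised, ion-pair-separated potassium enolate that the hard electrophile methyl triflate should methylate on oxygen; the 4E isomer drawn is the expected and thermodynamically preferred one, and any 4Z isomer would be taken on unseparated because step 10 turns C4=C5 into a single bond.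

Step 10
Reactants: 16 methyl (2E,4E,7R,8E)-9-(5,7-dimethoxy-2,2-dimethyl-2H-chromen-8-yl)-3,5-dimethoxy-7-methylnona-2,4,8-trienoate
Product: 19 2-[(2S,3E)-4-(5,7-dimethoxy-2,2-dimethyl-2H-chromen-8-yl)but-3-en-2-yl]-3,5-dimethoxyphenol, via lithium trienolate 17 (not isolated), via cyclohexadienone 18 (not isolated)
Conditions: LiN(i-Pr)2 (1.2 equiv), THF, −78 °C → rt; aq NH4Cl
Reagents that add atoms: none
Why: Proposed new method: LiN(i-Pr)2 removes a proton from C6 (the CH2 between the C5 enol ether and the stereocentre), the only position whose anion is delocalised through the dienoate onto the ester oxygen; in this trienolate the former C2=C3 and C4=C5 bonds are single bonds, so whichever enol-ether geometry step 9 delivers can reach the coiled form in which C6 lies over C1. C6 then bonds to the ester carbon C1 in a 6-(enolendo)-exo-trig Claisen (Dieckmann-type) closure, equally describable as a 6π-electrocyclisation of a 1-oxidotriene, methoxide is expelled and cyclohexadienone 18 tautomerises to the phenoxide, which makes the sequence irreversible. The closest known reaction type is the base-induced Claisen cyclisation of 3,5-dioxoalkanoates and their derivatives to phloroglucinols; the version masked as two methyl enol ethers has not been shown. No stereocentre is created: the sp3 ring carbon of 18 is lost on aromatisation and the existing centre next to it is never deprotonated, so 7R in the chain becomes 2S in the phenol only through the change in substituent priority. The selectivity needed is deprotonation at C6 rather than at the allylic C7–H, which the large acidity gap supplies, and base is held near 1.2 equivalents and the temperature at or below rt so that the doubly activated benzylic/allylic C–H of 19, further shielded by the adjacent phenoxide charge, is left alone. Because two of the three oxygens arrive as methyl ethers, the only free OH of 19 is the one next to the single open ortho carbon, exactly what step 11 needs.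

Step 11
Reactants: 19 2-[(2S,3E)-4-(5,7-dimethoxy-2,2-dimethyl-2H-chromen-8-yl)but-3-en-2-yl]-3,5-dimethoxyphenol; 20 3-methylbut-2-enal
Product: 21 8-[(2S,3E)-4-(5,7-dimethoxy-2,2-dimethyl-2H-chromen-8-yl)but-3-en-2-yl]-5,7-dimethoxy-2,2-dimethyl-2H-chromene (CNP0198894.2)
Conditions: ethylenediammonium diacetate (10 mol %), toluene, 90 °C
Reagents that add atoms: none
Why: Amine-salt-catalysed chromene annulation of a phenol with an enal, in which iminium activation of 20, C-alkylation at the only free ortho carbon of 19, loss of the amine and oxa-6π electrocyclisation close the ring B pyran, while the near-neutral catalyst should spare the electron-rich styrene and the stereocentre.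

**Compound list**
1 | 2-hydroxy-4,6-dimethoxybenzaldehyde | COc1cc(O)c(C=O)c(OC)c1 | starting material
2 | 3-chloro-3-methylbut-1-yne | C#CC(C)(C)Cl | starting material
3 | 2,4-dimethoxy-6-[(2-methylbut-3-yn-2-yl)oxy]benzaldehyde | COc1cc(OC)c(C=O)c(OC(C)(C)C#C)c1 | intermediate
4 | 5,7-dimethoxy-2,2-dimethyl-2H-chromene-8-carbaldehyde | O=Cc1c(OC)cc(OC)c2c1OC(C)(C)C=C2 | intermediate
5 | 8-ethynyl-5,7-dimethoxy-2,2-dimethyl-2H-chromene | C#Cc1c(OC)cc(OC)c2c1OC(C)(C)C=C2 | intermediate
6 | 2-[(E)-2-(5,7-dimethoxy-2,2-dimethyl-2H-chromen-8-yl)ethenyl]-1,3,2-benzodioxaborole | B1(Oc2ccccc2O1)/C=C/c3c(OC)cc(OC)c4c3OC(C)(C)C=C4 | intermediate (not isolated)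
7 | [(E)-2-(5,7-dimethoxy-2,2-dimethyl-2H-chromen-8-yl)ethenyl]boronic acid | OB(O)/C=C/c1c(OC)cc(OC)c2c1OC(C)(C)C=C2 | intermediate
8 | methyl (2E)-but-2-enoate | C/C=C/C(=O)OC | starting material
9 | methyl (3R,4E)-5-(5,7-dimethoxy-2,2-dimethyl-2H-chromen-8-yl)-3-methylpent-4-enoate | COC(=O)C[C@@H](C)/C=C/c1c(OC)cc(OC)c2c1OC(C)(C)C=C2 | intermediate
10 | (3R,4E)-5-(5,7-dimethoxy-2,2-dimethyl-2H-chromen-8-yl)-N-methoxy-N,3-dimethylpent-4-enamide | CON(C)C(=O)C[C@@H](C)/C=C/c1c(OC)cc(OC)c2c1OC(C)(C)C=C2 | intermediate
11 | methyl 3-oxobutanoate | COC(=O)CC(C)=O | starting material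
12 | methyl (2E)-3-methoxybut-2-enoate | COC(=O)/C=C(/OC)C | intermediate
13 | lithium 1,3-dimethoxybuta-1,3-dien-1-olate (γ-lithiated 12) | [Li+].[O-]C(OC)=CC(OC)=C | intermediate (not isolated)
14 | methyl (2E,7R,8E)-9-(5,7-dimethoxy-2,2-dimethyl-2H-chromen-8-yl)-3-methoxy-7-methyl-5-oxonona-2,8-dienoate | COC(=O)/C=C(/OC)CC(=O)C[C@@H](C)/C=C/c1c(OC)cc(OC)c2c1OC(C)(C)C=C2 | intermediate
15 | potassium C4=C5 enolate of 14 (oxygen on C5, geometry open) | [K+].COC(=O)/C=C(/OC)C=C([O-])C[C@@H](C)/C=C/c1c(OC)cc(OC)c2c1OC(C)(C)C=C2 | intermediate (not isolated)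
16 | methyl (2E,4E,7R,8E)-9-(5,7-dimethoxy-2,2-dimethyl-2H-chromen-8-yl)-3,5-dimethoxy-7-methylnona-2,4,8-trienoate | COC(=O)/C=C(/OC)\C=C(\OC)C[C@@H](C)/C=C/c1c(OC)cc(OC)c2c1OC(C)(C)C=C2 | intermediate
17 | lithium trienolate of 16 (C6 deprotonated, charge on the ester oxygen) | [Li+].[O-]C(OC)=CC(OC)=CC(OC)=C[C@@H](C)/C=C/c1c(OC)cc(OC)c2c1OC(C)(C)C=C2 | intermediate (not isolated)
18 | 6-[(3E)-4-(5,7-dimethoxy-2,2-dimethyl-2H-chromen-8-yl)but-3-en-2-yl]-3,5-dimethoxycyclohexa-2,4-dien-1-one (keto tautomer of 19, side-chain centre as in 19) | O=C1C=C(OC)C=C(OC)C1[C@@H](C)/C=C/c2c(OC)cc(OC)c3c2OC(C)(C)C=C3 | intermediate (not isolated)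
19 | 2-[(2S,3E)-4-(5,7-dimethoxy-2,2-dimethyl-2H-chromen-8-yl)but-3-en-2-yl]-3,5-dimethoxyphenol | COc1cc(OC)c(/C=C/[C@H](C)c2c(OC)cc(OC)cc2O)c2c1C=CC(C)(C)O2 | intermediate
20 | 3-methylbut-2-enal | CC(C)=CC=O | starting material
21 | 8-[(2S,3E)-4-(5,7-dimethoxy-2,2-dimethyl-2H-chromen-8-yl)but-3-en-2-yl]-5,7-dimethoxy-2,2-dimethyl-2H-chromene | COc1cc(OC)c(/C=C/[C@H](C)c2c(OC)cc(OC)c3c2OC(C)(C)C=C3)c2c1C=CC(C)(C)O2 | target

**Step count**
Total: 11 steps. Longest linear sequence: 10 steps (steps 1–6 and 8–11, from 1); step 7 is a one-step side branch.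

**Steps most likely to fail**

Step 10. The trienolate may not close: it can stay in an extended geometry and simply be reprotonated on work-up to a deconjugated isomer, or excess base may erode the stereocentre once the arene has formed. The fallback sets out from 14 and uses the known base-induced Claisen cyclisation of a 3,5-dioxoalkanoate derivative. With about 2.5 equivalents of LiN(i-Pr)2 in THF (−78 °C → rt) the C4,C6-dianion of 14 closes through C6 onto the ester carbon and gives the symmetrical resorcinol 2-[(2S,3E)-4-(5,7-dimethoxy-2,2-dimethyl-2H-chromen-8-yl)but-3-en-2-yl]-5-methoxybenzene-1,3-diol F1. One equivalent of 20 with ethylenediammonium diacetate annulates either of its two equivalent OH/ortho-carbon pairs to 8-[(2S,3E)-4-(5,7-dimethoxy-2,2-dimethyl-2H-chromen-8-yl)but-3-en-2-yl]-5-methoxy-2,2-dimethyl-2H-chromen-7-ol F2. MeI and K2CO3 in acetone then methylate the remaining phenol, and the route is rejoined at 21. The price is one more step and the need to stop the annulation after one ring.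

Step 9. Methylation may go to carbon C4 instead of oxygen, or the enolate may lactonise onto the ester to a 4-methoxy-2-pyranone before it is trapped. The fallback sets out from 14 and makes the enol ether through the ketal instead of the enolate. HC(OMe)3 in MeOH with a trace of pyridinium p-toluenesulfonate converts the C5 ketone into methyl (2E,7R,8E)-9-(5,7-dimethoxy-2,2-dimethyl-2H-chromen-8-yl)-3,5,5-trimethoxy-7-methylnona-2,8-dienoate F3. Me3SiOTf with i-Pr2NEt in CH2Cl2 at −20 °C then removes one methoxy group toward C4, the conjugating side, and returns to the route at 16.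

Step 5. Protodeboronation of the electron-rich alkenylboronic acid may outrun transmetalation, and facial control with the weakly coordinating ester acceptor may be incomplete. The fallback sets out from 4 and sets the same centre by hydride delivery instead of alkenyl delivery. Horner–Wadsworth–Emmons reaction of 4 with methyl (2E)-4-(diethoxyphosphoryl)-3-methylbut-2-enoate (NaH, THF) gives methyl (2E,4E)-5-(5,7-dimethoxy-2,2-dimethyl-2H-chromen-8-yl)-3-methylpenta-2,4-dienoate F4. Copper hydride 1,4-reduction (CuCl, NaOt-Bu, the hand of p-Tol-BINAP that gives 3R, polymethylhydrosiloxane, toluene) reduces only the C2=C3 bond and returns to the route at 9, bypassing steps 3 and 4.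

Further compounds
F1 | step 10 | 2-[(2S,3E)-4-(5,7-dimethoxy-2,2-dimethyl-2H-chromen-8-yl)but-3-en-2-yl]-5-methoxybenzene-1,3-diol | Oc1cc(OC)cc(O)c1[C@@H](C)/C=C/c1c(OC)cc(OC)c2c1OC(C)(C)C=C2
F2 | step 10 | 8-[(2S,3E)-4-(5,7-dimethoxy-2,2-dimethyl-2H-chromen-8-yl)but-3-en-2-yl]-5-methoxy-2,2-dimethyl-2H-chromen-7-ol | COc1cc(OC)c(/C=C/[C@H](C)c2c(O)cc(OC)c3c2OC(C)(C)C=C3)c2c1C=CC(C)(C)O2
F3 | step 9 | methyl (2E,7R,8E)-9-(5,7-dimethoxy-2,2-dimethyl-2H-chromen-8-yl)-3,5,5-trimethoxy-7-methylnona-2,8-dienoate | COC(=O)/C=C(/OC)CC(OC)(OC)C[C@@H](C)/C=C/c1c(OC)cc(OC)c2c1OC(C)(C)C=C2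
F4 | step 5 | methyl (2E,4E)-5-(5,7-dimethoxy-2,2-dimethyl-2H-chromen-8-yl)-3-methylpenta-2,4-dienoate | COC(=O)/C=C(\C)/C=C/c1c(OC)cc(OC)c2c1OC(C)(C)C=C2
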